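**Plan** (atom labels: longipinane numbering)

- Retrosynthesis: the C-9 and C-14 angelates and the C-7 acetate come off last; the C-1 ketone goes back to allylic C–H oxidation of the C-2=C-3 olefin, and the C-9 carbinol to a C-9 ketone.
- The cyclobutane bond C-4–C-10 is cut next. C-10 is the α-carbon of the C-9 ketone (stored as the exocyclic enone C-10=C-13) and C-4 is an allylic carbon of the cyclohexene ring; the two lie 1,3 to each other across the cis ring fusion C-5/C-11 of a bicyclo[5.4.0]undecene (a 4,10-secolongipinene).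
- That bicycle is cut at C-4–C-5 and C-1–C-11 (Diels–Alder with isoprene); the seven-membered ring is cut at C-5=C-11 (metathesis) and C-6–C-7 (iridium-catalysed allylation).
- Forward: seven-membered ring first, six-membered ring second, cyclobutane last by a hydride-triggered enolate alkylation, then C-1 oxidation and the three esters.
- Stereochemistry: C-6 from the chiral iridium catalyst; C-5/C-11 from Diels–Alder addition anti to the silyloxymethyl group; C-7 by hydroxyl-directed reduction; C-4/C-10 by SN2 inversion under ring constraint; C-9 by Evans–Tishchenko reduction, which also places the acetate.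

Key step: step 14

Remark: C-1 is the ring ketone, C-4 and C-11 the bridgeheads, C-5 (CH) and C-10 (C–CH3) the one-carbon bridges, C-6 the quaternary carbon, C-14 its oxygenated methyl, C-13 the methyl on C-10. The carbinol configuration that accompanies C-6 in step 1 is assumed to be the anti one; it is erased in step 4, so either epimer serves.

Step 1
Reactants: 1 hex-5-en-1-ol; 2 2-methyl-2-vinyloxirane
Product: 4 (2S,3S)-2-ethenyl-2-methyloct-7-ene-1,3-diol, via hex-5-enal 3 (not isolated)
Conditions: cyclometallated π-allyl-Ir C,O-benzoate catalyst with Tol-BINAP (5 mol%, antipode chosen for 2S), K3PO4 (5 mol%), THF, 45 °C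
Reagents that add atoms: none
Why: Iridium-catalysed transfer-hydrogenative tert-(hydroxy)prenylation, in which the alcohol is dehydrogenated to 3 and this is captured through a closed chair transition state by the allyliridium formed from 2, so the ligand should fix the quaternary centre C-6.

Step 2
Reactants: 4 (2S,3S)-2-ethenyl-2-methyloct-7-ene-1,3-diol
Product: 5 (2S,3S)-1-(tert-butyldiphenylsilyloxy)-2-ethenyl-2-methyloct-7-en-3-ol
Conditions: TBDPSCl, imidazole, CH2Cl2, 0 °C
Reagents that add atoms: tert-butyldiphenylsilyl chloride, CC(C)(C)[Si](Cl)(c1ccccc1)c1ccccc1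
Why: Selective silyl ether formation at the unhindered primary hydroxyl over the neopentyl secondary one, which also makes the C-14 arm much bulkier than the C-6 methyl for step 5.

Step 3
Reactants: 5 (2S,3S)-1-(tert-butyldiphenylsilyloxy)-2-ethenyl-2-methyloct-7-en-3-ol
Product: 6 (1S,2S)-2-[(tert-butyldiphenylsilyloxy)methyl]-2-methylcyclohept-3-en-1-ol
Conditions: Grubbs II catalyst (5 mol%), CH2Cl2 (0.005 M), 40 °C
Reagents that add atoms: none
Why: Ring-closing metathesis of the two terminal vinyl groups should close the seven-membered ring with loss of ethene, a cis ring olefin being the only possible geometry.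

Step 4
Reactants: 6 (1S,2S)-2-[(tert-butyldiphenylsilyloxy)methyl]-2-methylcyclohept-3-en-1-ol
Product: 8 (4S)-4-[(tert-butyldiphenylsilyloxy)methyl]-4-methylcyclohept-2-ene-1,5-dione, via ketone 7 (not isolated)
Conditions: CrO3, 3,5-dimethylpyrazole (excess), CH2Cl2, −20 → 0 °C
Reagents that add atoms: chromium trioxide, O=[Cr](=O)=O
Why: The chromium(VI)–pyrazole complex oxidizes the carbinol and then the only allylic methylene (C-10, since the other allylic carbon C-6 is quaternary) in a one-pot alcohol oxidation and allylic C–H oxidation.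

Step 5
Reactants: 8 (4S)-4-[(tert-butyldiphenylsilyloxy)methyl]-4-methylcyclohept-2-ene-1,5-dione; 9 isoprene
Product: 10 14-(tert-butyldiphenylsilyloxy)-13-nor-4,10-secolongipin-2-ene-7,10-dione (cis-fused, H-5 and H-11 cis, C-4 on the side of the C-6 methyl)
Conditions: isoprene (5 equiv), EtAlCl2 (0.3 equiv), CH2Cl2, −30 → 0 °C
Reagents that add atoms: none
Why: Lewis-acid-catalysed Diels–Alder reaction in which the para rule puts the diene methyl on C-3, suprafacial addition gives the cis ring fusion, and the diene should approach the enone face anti to the bulky silyloxymethyl group on the neighbouring quaternary C-6.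

Step 6
Reactants: 10 14-(tert-butyldiphenylsilyloxy)-13-nor-4,10-secolongipin-2-ene-7,10-dione
Product: 11 14-hydroxy-13-nor-4,10-secolongipin-2-ene-7,10-dione
Conditions: HF·pyridine, pyridine, THF, 0 °C → rt
Reagents that add atoms: none
Why: Fluoride-mediated desilylation frees the primary hydroxyl as the directing group for step 7 under conditions that neither enolize C-11 nor cleave the β-hydroxy ketone.

Step 7
Reactants: 11 14-hydroxy-13-nor-4,10-secolongipin-2-ene-7,10-dione
Product: 12 7,14-dihydroxy-13-nor-4,10-secolongipin-2-en-10-one (7-OH trans to C-14)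
Conditions: Me4NBH(OAc)3, MeCN–AcOH (1:1), −30 °C
Reagents that add atoms: none
Why: Evans–Saksena directed reduction, in which the acetoxyborohydride bound to the C-14 hydroxyl delivers hydride to the β-ketone C-7 from the hydroxymethyl face and so gives the C-7 alcohol trans to C-14, while the undirected C-10 ketone should stay untouched.

Step 8
Reactants: 12 7,14-dihydroxy-13-nor-4,10-secolongipin-2-en-10-one
Product: 13 7,14-O-isopropylidene-7,14-dihydroxy-13-nor-4,10-secolongipin-2-en-10-one
Conditions: 2-methoxypropene, PPTS (cat.), CH2Cl2, 0 °C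
Reagents that add atoms: 2-methoxypropene, COC(C)=C
Why: Acid-catalysed acetonide formation protects the 1,3-diol as a trans-fused 1,3-dioxane that should survive the bases, hydride and oxidants of steps 9–15.

Step 9
Reactants: 13 7,14-O-isopropylidene-7,14-dihydroxy-13-nor-4,10-secolongipin-2-en-10-one
Product: 15 9-hydroxy-7,14-O-isopropylidene-7,14-dihydroxy-13-nor-4,10-secolongipin-2-en-10-one (C-9 epimers), via potassium enolate 14 (not isolated)
Conditions: KHMDS, THF, −78 °C; 2-(phenylsulfonyl)-3-phenyloxaziridine, −78 °C; NH4Cl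
Reagents that add atoms: 2-(phenylsulfonyl)-3-phenyloxaziridine, O=S(=O)(N1OC1c1ccccc1)c1ccccc1
Why: Kinetic deprotonation at the C-9 methylene (not at the tertiary ring-fusion C-11 H) and oxaziridine α-hydroxylation of the potassium enolate install the C-9 oxygen, whose configuration is irrelevant because it becomes a ketone.

Step 10
Reactants: 15 9-hydroxy-7,14-O-isopropylidene-7,14-dihydroxy-13-nor-4,10-secolongipin-2-en-10-one
Product: 16 7,14-O-isopropylidene-4,10-secolongipina-2,10(13)-diene-7,9,14-triol (9-OH free, C-9 epimers)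
Conditions: Ph3PCH3Br (4 equiv), KOtBu (3.8 equiv), THF, 0 °C → rt
Reagents that add atoms: methyltriphenylphosphonium bromide, C[P+](c1ccccc1)(c1ccccc1)c1ccccc1.[Br-]
Why: Wittig methylenation turns the C-10 ketone into the exocyclic methylene that becomes C-13, the excess ylide covering the free hydroxyl.

Step 11
Reactants: 16 7,14-O-isopropylidene-4,10-secolongipina-2,10(13)-diene-7,9,14-triol
Product: 17 7,14-O-isopropylidene-7,14-dihydroxy-4,10-secolongipina-2,10(13)-dien-9-one
Conditions: Dess–Martin periodinane, NaHCO3, CH2Cl2, 0 °C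
Reagents that add atoms: none
Why: Dess–Martin oxidation of the allylic alcohol gives the α-methylene ketone, the latent C-10 enolate, without base.

Step 12
Reactants: 17 7,14-O-isopropylidene-7,14-dihydroxy-4,10-secolongipina-2,10(13)-dien-9-one
Product: 18 4-hydroxy-7,14-O-isopropylidene-7,14-dihydroxy-4,10-secolongipina-2,10(13)-dien-9-one (4-OH cis to H-5 and H-11)
Conditions: SeO2 (0.5 equiv), t-BuOOH (3 equiv), CH2Cl2, rt
Reagents that add atoms: tert-butyl hydroperoxide, CC(C)(C)OO (oxygen relayed by catalytic SeO2)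
Why: Selenium dioxide allylic hydroxylation (ene reaction, then [2,3]-shift) should attack the electron-rich trisubstituted C-2=C-3 olefin and not the electron-poor enone, at the ring CH2 on its more substituted end (C-4) and from the convex face, which places the hydroxyl anti to C-10.

Step 13
Reactants: 18 4-hydroxy-7,14-O-isopropylidene-7,14-dihydroxy-4,10-secolongipina-2,10(13)-dien-9-one
Product: 19 4-methanesulfonyloxy-7,14-O-isopropylidene-7,14-dihydroxy-4,10-secolongipina-2,10(13)-dien-9-one
Conditions: Ms2O, Et3N, CH2Cl2, −40 °C, used at once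
Reagents that add atoms: methanesulfonic anhydride, CS(=O)(=O)OS(C)(=O)=O
Why: Sulfonylation with retention at C-4 makes the leaving group, and the anhydride avoids chloride, which could displace the allylic mesylate with inversion.

Step 14
Reactants: 19 4-methanesulfonyloxy-7,14-O-isopropylidene-7,14-dihydroxy-4,10-secolongipina-2,10(13)-dien-9-one
Product: 21 7,14-O-isopropylidene-7,14-dihydroxylongipin-2-en-9-one, via lithium enolate 20 (not isolated)
Conditions: L-Selectride (1.05 equiv), THF, −78 °C, then −78 → 0 °C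
Reagents that add atoms: none
Why: L-Selectride adds hydride to the exocyclic methylene carbon C-13 of the enone, which creates the C-13 methyl and, regiospecifically, the tetrasubstituted lithium enolate 20 at C-10; its α-carbon, held under the cyclohexene by the cis ring fusion, displaces the C-4 mesylate from the rear. The closest known reaction types are the conjugate reduction–alkylation of enones with trialkylborohydrides and the intramolecular alkylation of ketone enolates by 1,3-disposed sulfonates, the classical entry to bicyclo[3.1.1]heptanes. The cyclobutane closes in the 4-(enolexo)-exo-tet mode, and the same bond completes the bicyclo[3.1.1]heptene and the second seven-membered ring. C-4 is set by inversion (leaving group on the convex face, nucleophile from the concave face), and C-10 has no choice, because C-9 must stay in the seven-membered ring and the bond can only form on the face where C-4 lies, which puts the methyl over the olefin bridge. The step needs C- over O-alkylation, SN2 over SN2′ attack and the C-10 over the C-8 enolate: O-alkylation would give an anti-Bredt bridgehead enol ether, direct displacement is the normal course for a lithium enolate and a secondary sulfonate lying 1,3 to it, and the enolate arises by hydride addition and not by deprotonation, so the C-8 enolate that could expel the C-7 oxygen should never form.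

Step 15
Reactants: 21 7,14-O-isopropylidene-7,14-dihydroxylongipin-2-en-9-one
Product: 22 7,14-O-isopropylidene-7,14-dihydroxylongipin-2-ene-1,9-dione
Conditions: CrO3, 3,5-dimethylpyrazole, CH2Cl2, −20 °C
Reagents that add atoms: chromium trioxide, O=[Cr](=O)=O
Why: Chromium(VI) allylic C–H oxidation of the pinene-type olefin at its only allylic methylene C-1 (the bridgehead C-4 H cannot give a conjugated ketone) should give the verbenone-type enone.

Step 16
Reactants: 22 7,14-O-isopropylidene-7,14-dihydroxylongipin-2-ene-1,9-dione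
Product: 23 7,14-dihydroxylongipin-2-ene-1,9-dione
Conditions: AcOH–H2O–THF (3:1:1), 40 °C
Reagents that add atoms: none
Why: Mild aqueous acid hydrolyses the acetonide, and the enone and cyclobutane should tolerate it as verbenone does.

Step 17
Reactants: 23 7,14-dihydroxylongipin-2-ene-1,9-dione
Product: 24 14-angeloyloxy-7-hydroxylongipin-2-ene-1,9-dione
Conditions: angelic acid (1.2 equiv), 2,4,6-trichlorobenzoyl chloride, Et3N, toluene, rt; then 23, DMAP (cat.), 0 °C
Reagents that add atoms: angelic acid, C/C=C(/C)C(=O)O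
Why: Yamaguchi mixed-anhydride esterification at low temperature should acylate the primary hydroxyl selectively over the secondary C-7 hydroxyl with the Z geometry intact, and capping O-14 first removes the site to which the later C-7 acetate could migrate.

Step 18
Reactants: 24 14-angeloyloxy-7-hydroxylongipin-2-ene-1,9-dione
Product: 25 7-acetoxy-14-angeloyloxy-9-hydroxylongipin-2-en-1-one
Conditions: SmI2 (0.3 equiv), MeCHO (10 equiv), THF, −10 °C
Reagents that add atoms: acetaldehyde, CC=O
Why: Evans–Tishchenko reduction, in which the samarium-bound hemiacetal of the C-7 hydroxyl and acetaldehyde delivers hydride intramolecularly to the C-9 ketone, should give the 7,9-anti diol with the acetate already on O-7 and the C-9 hydroxyl free.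

Step 19
Reactants: 25 7-acetoxy-14-angeloyloxy-9-hydroxylongipin-2-en-1-one
Product: 26 7-acetoxy-9,14-diangeloyloxylongipin-2-en-1-one (target)
Conditions: angelic acid, 2,4,6-trichlorobenzoyl chloride, Et3N, toluene, rt; then 25, DMAP, 60 °C
Reagents that add atoms: angelic acid, C/C=C(/C)C(=O)O
Why: Yamaguchi esterification of the remaining hindered C-9 hydroxyl with angelic acid should complete the target.

**Compound list**

1 | hex-5-en-1-ol | C=CCCCCO | starting material
2 | 2-methyl-2-vinyloxirane | CC1(C=C)CO1 | starting material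
3 | hex-5-enal | C=CCCCC=O | intermediate
4 | (2S,3S)-2-ethenyl-2-methyloct-7-ene-1,3-diol | OC[C@](C)(C=C)[C@@H](O)CCCC=C | intermediate
5 | (2S,3S)-1-(tert-butyldiphenylsilyloxy)-2-ethenyl-2-methyloct-7-en-3-ol | CC(C)(C)[Si](c1ccccc1)(c1ccccc1)OC[C@](C)(C=C)[C@@H](O)CCCC=C | intermediate
6 | (1S,2S)-2-[(tert-butyldiphenylsilyloxy)methyl]-2-methylcyclohept-3-en-1-ol | CC(C)(C)[Si](c1ccccc1)(c1ccccc1)OC[C@]1(C)C=CCCC[C@@H]1O | intermediate
7 | (2S)-2-[(tert-butyldiphenylsilyloxy)methyl]-2-methylcyclohept-3-en-1-one | CC(C)(C)[Si](c1ccccc1)(c1ccccc1)OC[C@]1(C)C=CCCCC1=O | intermediate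
8 | (4S)-4-[(tert-butyldiphenylsilyloxy)methyl]-4-methylcyclohept-2-ene-1,5-dione | CC(C)(C)[Si](c1ccccc1)(c1ccccc1)OC[C@]1(C)C=CC(=O)CCC1=O | intermediate
9 | isoprene | C=CC(C)=C | starting material
10 | 14-(tert-butyldiphenylsilyloxy)-13-nor-4,10-secolongipin-2-ene-7,10-dione (cis-fused) | CC(C)(C)[Si](c1ccccc1)(c1ccccc1)OC[C@]1(C)[C@H]2CC(C)=CC[C@H]2C(=O)CCC1=O | intermediate
11 | 14-hydroxy-13-nor-4,10-secolongipin-2-ene-7,10-dione | OC[C@]1(C)[C@H]2CC(C)=CC[C@H]2C(=O)CCC1=O | intermediate
12 | 7,14-dihydroxy-13-nor-4,10-secolongipin-2-en-10-one (7-OH trans to C-14) | OC[C@]1(C)[C@H]2CC(C)=CC[C@H]2C(=O)CC[C@H]1O | intermediate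
13 | 7,14-O-isopropylidene-7,14-dihydroxy-13-nor-4,10-secolongipin-2-en-10-one | CC1(C)OC[C@]2(C)[C@H]3CC(C)=CC[C@H]3C(=O)CC[C@H]2O1 | intermediate
14 | potassium 9(10)-enolate of 13 | CC1(C)OC[C@]2(C)[C@H]3CC(C)=CC[C@H]3C([O-])=CC[C@H]2O1.[K+] | intermediate
15 | 9-hydroxy derivative of 13 (C-9 epimers) | CC1(C)OC[C@]2(C)[C@H]3CC(C)=CC[C@H]3C(=O)C(O)C[C@H]2O1 | intermediate
16 | 7,14-O-isopropylidene-4,10-secolongipina-2,10(13)-diene-7,9,14-triol (C-9 epimers) | CC1(C)OC[C@]2(C)[C@H]3CC(C)=CC[C@H]3C(=C)C(O)C[C@H]2O1 | intermediate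
17 | 7,14-O-isopropylidene-7,14-dihydroxy-4,10-secolongipina-2,10(13)-dien-9-one | CC1(C)OC[C@]2(C)[C@H]3CC(C)=CC[C@H]3C(=C)C(=O)C[C@H]2O1 | intermediate
18 | 4-hydroxy derivative of 17 (4-OH cis to H-5) | CC1(C)OC[C@]2(C)[C@H]3[C@H](O)C(C)=CC[C@H]3C(=C)C(=O)C[C@H]2O1 | intermediate
19 | 4-O-mesylate of 18 | CC1(C)OC[C@]2(C)[C@H]3[C@H](OS(C)(=O)=O)C(C)=CC[C@H]3C(=C)C(=O)C[C@H]2O1 | intermediate
20 | lithium 9(10)-enolate formed from 19 (C-13 now methyl) | CC1(C)OC[C@]2(C)[C@H]3[C@H](OS(C)(=O)=O)C(C)=CC[C@H]3C(C)=C([O-])C[C@H]2O1.[Li+] | intermediate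
21 | 7,14-O-isopropylidene-7,14-dihydroxylongipin-2-en-9-one | CC1(C)OC[C@]2(C)[C@@H]3[C@H]4CC=C(C)[C@@H]3[C@@]4(C)C(=O)C[C@H]2O1 | intermediate
22 | 7,14-O-isopropylidene-7,14-dihydroxylongipin-2-ene-1,9-dione | CC1(C)OC[C@]2(C)[C@@H]3[C@H]4C(=O)C=C(C)[C@@H]3[C@@]4(C)C(=O)C[C@H]2O1 | intermediate
23 | 7,14-dihydroxylongipin-2-ene-1,9-dione | OC[C@]1(C)[C@@H]2[C@H]3C(=O)C=C(C)[C@@H]2[C@@]3(C)C(=O)C[C@H]1O | intermediate
24 | 14-angeloyloxy-7-hydroxylongipin-2-ene-1,9-dione | C/C=C(/C)C(=O)OC[C@]1(C)[C@@H]2[C@H]3C(=O)C=C(C)[C@@H]2[C@@]3(C)C(=O)C[C@H]1O | intermediate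
25 | 7-acetoxy-14-angeloyloxy-9-hydroxylongipin-2-en-1-one (7,9-anti) | C/C=C(/C)C(=O)OC[C@]1(C)[C@@H]2[C@H]3C(=O)C=C(C)[C@@H]2[C@@]3(C)[C@H](O)C[C@H]1OC(C)=O | intermediate
26 | 7-acetoxy-9,14-diangeloyloxylongipin-2-en-1-one | C/C=C(/C)C(=O)OC[C@]1(C)[C@@H]2[C@H]3C(=O)C=C(C)[C@@H]2[C@@]3(C)[C@H](OC(=O)/C(C)=C\C)C[C@H]1OC(C)=O | target

**Count and risks**

Total step count: 19. Longest linear sequence: 19 steps (from 1 and 2; isoprene 9 enters at step 5).

Steps most likely to fail:

Step 14. The enolate may attack the far allyl terminus C-2 (SN2′) instead of C-4, or the allylic sulfonate may ionize or eliminate before the ring closes. The fallback sets out from 18 and comes back at 21, and removes the allyl system for the ring closure. Hydroxyl-directed epoxidation of 18 (VO(acac)2, t-BuOOH, CH2Cl2) gives the 2,3-epoxy alcohol F1, with the epoxide on the face of the 4-OH and away from C-10. Mesylation (Ms2O, Et3N) gives the epoxy mesylate F2, in which only direct displacement at C-4 is possible. The same L-Selectride reduction–alkylation gives the epoxy ketone F3. Rhenium-catalysed deoxygenation (MeReO3 cat., PPh3, benzene, rt) restores the C-2=C-3 olefin and gives 21.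

Step 5. The diene may add with poor facial selectivity, or syn to the silyloxymethyl group, because the two faces differ only through the C-6 substituents. The fallback sets out from 6 and comes back at 10, and uses the existing C-7 carbinol, which is cis to C-14, as a second shield on the same face. Silylation of 6 (TBSOTf, 2,6-lutidine) gives the bis-silyl ether F4. Allylic oxidation (CrO3, 3,5-dimethylpyrazole) gives the enone F5, which carries both bulky groups on one face. The Diels–Alder reaction with isoprene (EtAlCl2) gives the adduct F6. Selective removal of the secondary TBS group (PPTS, MeOH) gives the hydroxy ketone F7, and Dess–Martin oxidation gives 10.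

Step 19. The forcing acylation of the hindered C-9 carbinol may isomerize the activated angelate to the tiglate (Z to E) and let the C-7 acetate migrate. The fallback sets out from 25 and comes back at 26, and builds the Z-enoate on the molecule. Esterification of 25 with 2-[bis(2,2,2-trifluoroethoxy)phosphoryl]propanoic acid (EDC, DMAP, CH2Cl2, rt) gives the phosphonate ester F8. Still–Gennari olefination with acetaldehyde (KHMDS, 18-crown-6, THF, −78 °C) should then give the Z-2-methylbut-2-enoate 26.

Further compounds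
F1 | step 14 | 2,3-epoxy-4-hydroxy-7,14-O-isopropylidene-7,14-dihydroxy-4,10-secolongipin-10(13)-en-9-one (epoxide cis to 4-OH) | CC1(C)OC[C@]2(C)[C@H]3[C@H](O)[C@]4(C)O[C@@H]4C[C@H]3C(=C)C(=O)C[C@H]2O1
F2 | step 14 | 4-O-mesylate of F1 | CC1(C)OC[C@]2(C)[C@H]3[C@H](OS(C)(=O)=O)[C@]4(C)O[C@@H]4C[C@H]3C(=C)C(=O)C[C@H]2O1
F3 | step 14 | 2,3-epoxy-7,14-O-isopropylidene-7,14-dihydroxylongipinan-9-one | CC1(C)OC[C@]2(C)[C@@H]3[C@H]4C[C@H]5O[C@@]5(C)[C@@H]3[C@@]4(C)C(=O)C[C@H]2O1
F4 | step 5 | (1S,2S)-1-(tert-butyldimethylsilyloxy)-2-[(tert-butyldiphenylsilyloxy)methyl]-2-methylcyclohept-3-ene | CC(C)(C)[Si](c1ccccc1)(c1ccccc1)OC[C@]1(C)C=CCCC[C@@H]1O[Si](C)(C)C(C)(C)C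
F5 | step 5 | 5-(tert-butyldimethylsilyloxy)-4-[(tert-butyldiphenylsilyloxy)methyl]-4-methylcyclohept-2-en-1-one (OTBS cis to CH2OTBDPS) | CC(C)(C)[Si](c1ccccc1)(c1ccccc1)OC[C@]1(C)C=CC(=O)CC[C@@H]1O[Si](C)(C)C(C)(C)C
F6 | step 5 | 7-(tert-butyldimethylsilyloxy)-14-(tert-butyldiphenylsilyloxy)-13-nor-4,10-secolongipin-2-en-10-one (cis-fused, 7-O cis to C-14) | CC(C)(C)[Si](c1ccccc1)(c1ccccc1)OC[C@]1(C)[C@H]2CC(C)=CC[C@H]2C(=O)CC[C@@H]1O[Si](C)(C)C(C)(C)C
F7 | step 5 | 14-(tert-butyldiphenylsilyloxy)-7-hydroxy-13-nor-4,10-secolongipin-2-en-10-one (7-OH cis to C-14) | CC(C)(C)[Si](c1ccccc1)(c1ccccc1)OC[C@]1(C)[C@H]2CC(C)=CC[C@H]2C(=O)CC[C@@H]1O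
F8 | step 19 | 7-acetoxy-14-angeloyloxy-9-{2-[bis(2,2,2-trifluoroethoxy)phosphoryl]propanoyloxy}longipin-2-en-1-one | C/C=C(/C)C(=O)OC[C@]1(C)[C@@H]2[C@H]3C(=O)C=C(C)[C@@H]2[C@@]3(C)[C@H](OC(=O)C(C)P(=O)(OCC(F)(F)F)OCC(F)(F)F)C[C@H]1OC(C)=O
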